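**Strategy**

Cardopatine is the C2-symmetric head-to-head cyclodimer of one achiral enyne: the twofold axis of the cyclobutane bisects the C1–C2 bond (the two alkynyl-bearing methines) and the C3–C4 bond (the two methylenes). Disconnecting both bonds gives two molecules of 5-(but-3-en-1-ynyl)-2,2'-bithiophene, the monomer from which the ring presumably arises in the plant. The key step is this biomimetic [2+2] cyclodimerization, run as a radical-cation process under a chiral counteranion, so that the ring, both stereocenters and the whole skeleton should form in one operation from a precursor with no stereocenter. The monomer is assembled from 5-bromo-2,2'-bithiophene by two Sonogashira couplings.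

Key step: step 3

Remark: the sense of induction of the chiral anion in step 3 cannot be predicted, so whichever enantiomer a first run shows to favour the (1R,2R)-dimer is taken; compounds 5, 6 and 7 are photosensitizers and are handled under argon in amber glassware.

**Route**

Step 1
Reactants: 1 5-bromo-2,2'-bithiophene; 2 ethynyltrimethylsilane
Product: 3 5-[(trimethylsilyl)ethynyl]-2,2'-bithiophene
Conditions: Pd(PPh3)2Cl2 (2 mol%), CuI (4 mol%), Et3N/THF 1:1, 60 °C, argon
Reagents that add atoms: none
Why: Sonogashira coupling, in which zerovalent palladium inserts into the C–Br bond of the 2-bromothiophene, the copper acetylide transmetalates and reductive elimination forms the aryl–alkyne bond; no stereocenter is formed.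

Step 2
Reactants: 3 5-[(trimethylsilyl)ethynyl]-2,2'-bithiophene; 4 bromoethene (vinyl bromide, 1 M in THF)
Product: 6 5-(but-3-en-1-yn-1-yl)-2,2'-bithiophene, via 5-ethynyl-2,2'-bithiophene 5 (not isolated)
Conditions: K2CO3 (0.2 equiv), MeOH/THF, rt; then Pd(PPh3)4 (3 mol%), CuI (5 mol%), iPr2NH, 4 (3 equiv), rt, argon, dark
Reagents that add atoms: none
Why: Carbonate-catalysed methanolysis of the alkynyl C–Si bond frees the terminal alkyne, which undergoes a second Sonogashira coupling with the reactive vinyl bromide in the same flask, so that the air- and light-sensitive ethynylbithiophene is never handled; no stereocenter is formed.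

Step 3
Reactants: 6 5-(but-3-en-1-yn-1-yl)-2,2'-bithiophene (two molecules)
Product: 7 (1R,2R)-1,2-bis[(2,2'-bithiophen-5-yl)ethynyl]cyclobutane (cardopatine)
Conditions: 9-mesitylthioxanthylium salt of the IDPi anion {[3,3'-Ar2-BINOL-P(=NTf)]2N−, Ar = 3,5-(CF3)2C6H3, Tf = SO2CF3} (2 mol%, used as the enantiomer that delivers (1R,2R)-7), CH2Cl2 (0.05 M), −78 °C, green LEDs (525 nm), argon, stopped at about 80% conversion
Reagents that add atoms: none
Why: Proposed new method: photoinduced electron transfer from 6 to the excited thioxanthylium cation should give the radical cation of 6, which bonds through its terminal CH2 to the terminal CH2 of a neutral 6 (future C3–C4) and then collapses between the two propargylic carbons (future C1–C2) to the cyclobutane radical cation, reduced to 7 by the thioxanthyl radical or by 6 in a chain. The closest known reaction type is the radical-cation [2+2] cyclodimerization of electron-rich vinylarenes to trans-1,2-diarylcyclobutanes, including its enantioselective variant under a photoredox cation paired with a confined chiral imidodiphosphorimidate anion; a 1-hetaryl-1,3-enyne has not been used as substrate. The cyclobutane closes in a stepwise intermolecular [2+2] mode, by 1,4-combination of the cationic and radical termini of the tetramethylene intermediate, and the first bond creates no stereocenter. C1 and C2 are both set in that 1,4-combination: trans by mutual avoidance of the two rod-like alkynyl-bithienyl arms (the trans ring is also the more stable one), and (1R,2R) by the chiral anion, the only counterion any radical cation in the flask can have. Head-to-head regioselectivity is needed and is secured by the substrate, since only CH2–CH2 bonding leaves both spin and charge on propargylic carbons conjugated to bithienyl, while the alkyne spacer excludes the six-ring closure onto an arene known from styrene radical cations. Green light, which 6 does not absorb, should keep the racemic triplet dimerization silent, and stopping short of full conversion keeps 6 present as the preferred electron donor so that 7 is not reopened.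

**Compound list**

1 | 5-bromo-2,2'-bithiophene | Brc1ccc(-c2cccs2)s1 | starting material
2 | ethynyltrimethylsilane | C#C[Si](C)(C)C | starting material
3 | 5-[(trimethylsilyl)ethynyl]-2,2'-bithiophene | C[Si](C)(C)C#Cc1ccc(-c2cccs2)s1 | intermediate
4 | bromoethene (vinyl bromide) | C=CBr | starting material
5 | 5-ethynyl-2,2'-bithiophene | C#Cc1ccc(-c2cccs2)s1 | intermediate
6 | 5-(but-3-en-1-yn-1-yl)-2,2'-bithiophene | C=CC#Cc1ccc(-c2cccs2)s1 | intermediate
7 | (1R,2R)-1,2-bis[(2,2'-bithiophen-5-yl)ethynyl]cyclobutane (cardopatine) | C(#C[C@@H]1CC[C@H]1C#Cc1ccc(-c2cccs2)s1)c1ccc(-c2cccs2)s1 | target

**Step count and risks**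

Total step count: 3. Longest linear sequence: 3 steps (1 → 3 → 6 → 7).

The steps most likely to fail, in this order, are step 3, step 2 and step 1.

Step 3 (Proposed new method) may fail in three ways. Facial discrimination in the ring-closing bond formation inside the ion pair may be insufficient. Radical cations may couple oxidatively at the free 5'-position of the terminal thiophene and lead to oligomers. Energy transfer may open a racemic triplet channel. The fallback uses known chemistry, sets out from 6 and comes back at 7. A degassed, concentrated solution of 6 in benzene is irradiated at 365 nm, or at 405 nm with 2-isopropylthioxanthen-9-one as triplet sensitizer. This triplet [2+2] photodimerization runs through the bis-propargylic 1,4-diradical and is the way the dimer is thought to arise in the plant. It should give the racemic trans dimer, that is 7 together with its mirror image (1S,2S)-1,2-bis[(2,2'-bithiophen-5-yl)ethynyl]cyclobutane F1, besides the meso dimer cis-1,2-bis[(2,2'-bithiophen-5-yl)ethynyl]cyclobutane F2. F2 is removed by chromatography on silica gel. 7 is then separated from F1 by preparative HPLC on an immobilized amylose tris(3,5-dimethylphenylcarbamate) phase. The same chiral phase would also polish material of incomplete enantiomeric purity from the catalytic step.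

Step 2 may fail through oxidative homocoupling of the liberated terminal alkyne to the diyne, through escape of the volatile vinyl bromide before it couples, and through oligomerization of the enyne on concentration. The fallback makes the vinyl group by elimination instead of cross-coupling, sets out from 1 and comes back at 6. Sonogashira coupling of 1 with but-3-yn-1-ol (Pd(PPh3)2Cl2, CuI, Et3N, 60 °C) should give 4-(2,2'-bithiophen-5-yl)but-3-yn-1-ol F3. Mesylation (MsCl, Et3N, CH2Cl2, 0 °C) gives 4-(2,2'-bithiophen-5-yl)but-3-yn-1-yl methanesulfonate F4. E2 elimination through the acidic propargylic hydrogens (KOtBu, THF, 0 °C) should then deliver the conjugated enyne 6.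

Step 1 may fail if oxidative addition into the electron-rich bromothiophene is slow, so that copper-mediated homocoupling of ethynyltrimethylsilane and protodebromination outrun the cross-coupling. The fallback builds the alkyne by one-carbon homologation instead of coupling, sets out from 1 and comes back at 5. Bromine–lithium exchange (n-BuLi, THF, −78 °C) and quenching with DMF should give 2,2'-bithiophene-5-carbaldehyde F5. Seyferth–Gilbert homologation with dimethyl (1-diazo-2-oxopropyl)phosphonate (K2CO3, MeOH, rt) converts F5 into 5, which is isolated in this case and enters step 2 at its coupling stage.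

Further compounds
F1 | step 3 | (1S,2S)-1,2-bis[(2,2'-bithiophen-5-yl)ethynyl]cyclobutane (enantiomer of 7) | C(#C[C@H]1CC[C@@H]1C#Cc1ccc(-c2cccs2)s1)c1ccc(-c2cccs2)s1
F2 | step 3 | cis-1,2-bis[(2,2'-bithiophen-5-yl)ethynyl]cyclobutane (meso, isocardopatine) | C(#C[C@@H]1CC[C@@H]1C#Cc1ccc(-c2cccs2)s1)c1ccc(-c2cccs2)s1
F3 | step 2 | 4-(2,2'-bithiophen-5-yl)but-3-yn-1-ol | OCCC#Cc1ccc(-c2cccs2)s1
F4 | step 2 | 4-(2,2'-bithiophen-5-yl)but-3-yn-1-yl methanesulfonate | CS(=O)(=O)OCCC#Cc1ccc(-c2cccs2)s1
F5 | step 1 | 2,2'-bithiophene-5-carbaldehyde | O=Cc1ccc(-c2cccs2)s1
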